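Ring C of the flavan unit is cut twice, at O1–C8a and at C2–C3, which leads back to 3,4-bis(benzyloxy)benzaldehyde and an α-benzyloxy ketone whose ring A carries fluorine at the future C8a. A single base-mediated aldol/SNAr domino, a formal oxa-[4+2] annulation, exploits the C4 carbonyl twice: it makes C3 nucleophilic and activates the ortho carbon C8a for attack by the new C2 alkoxide O1. Transfer-hydrogenative kinetic resolution sets the absolute configuration and the C4 oxygen is then removed. The C8-lithiated catechin ether opens a Shi-derived trans-epoxide with inversion to attach the chalcane chain; hydrogenolysis finishes.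

Key step: step 3

Remark: compound 7 is formed as a racemate and is drawn as the (2R,3R) enantiomer that is carried on; 1,3,5-tris(benzyloxy)benzene and the L-fructose-derived Shi ketone are taken as purchasable.

Step 1
Reactants: 1 1,3,5-trifluorobenzene
Product: 2 1,3-bis(benzyloxy)-5-fluorobenzene
Conditions: BnOH (2.1 equiv), NaH (2.1 equiv), THF then NMP, 0 → 90 °C
Reagents that add atoms: benzyl alcohol, OCc1ccccc1
Why: Twofold SNAr by benzyloxide, each C–F bond being activated inductively by the two meta substituents; with two equivalents the third, least activated fluoride should remain.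

Step 2
Reactants: 2 1,3-bis(benzyloxy)-5-fluorobenzene; 3 2-(benzyloxy)acetic acid
Product: 4 2-(benzyloxy)-1-[2,4-bis(benzyloxy)-6-fluorophenyl]ethan-1-one
Conditions: (CF3CO)2O, 85% H3PO4 (cat.), MeCN, 0 → 23 °C
Reagents that add atoms: none
Why: Friedel–Crafts acylation by the mixed trifluoroacetic anhydride of 3; attack is expected para to one benzyloxy group and ortho to the small fluorine rather than at the hindered carbon between the two ether groups, as in the Vilsmeier formylation of 3,5-dialkoxyfluorobenzenes.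

Step 3
Reactants: 4 2-(benzyloxy)-1-[2,4-bis(benzyloxy)-6-fluorophenyl]ethan-1-one; 5 3,4-bis(benzyloxy)benzaldehyde
Product: 7 rac-(2R,3R)-3,5,7-tris(benzyloxy)-2-[3,4-bis(benzyloxy)phenyl]chroman-4-one, via potassium aldolate 6 (not isolated)
Conditions: KOt-Bu (1.2 equiv), THF/DMF (4:1), −40 → 0 °C; AcOH
Reagents that add atoms: none
Why: The potassium enolate of 4 adds to aldehyde 5 (C2–C3), and the alkoxide oxygen of 6 then attacks the fluorine-bearing ring A carbon in an intramolecular SNAr through a Meisenheimer adduct stabilised by the ortho carbonyl, expelling fluoride (O1–C8a); the closest known reaction type is the tandem aldol/SNAr annulation of ortho-fluoroaryl ketones. Ring C closes by a 6-exo addition–elimination at the sp2 carbon C8a, a formal oxa-[4+2] annulation in which the aldehyde C=O is the two-atom partner. C2 and C3 are new: C3, α to the ketone, equilibrates under the base to the diequatorial 2,3-trans isomer, so the relative configuration is under thermodynamic control, while the product is racemic and its absolute configuration is selected in step 4. The step needs ring closure to outrun loss of water from the aldolate and attack of tert-butoxide on the C–F bond; the six-membered transition state, the ketone-activated ortho fluoride and the low temperature should secure this, and retro-aldol is harmless because only the cyclisation is irreversible.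

Step 4
Reactants: 7 rac-(2R,3R)-3,5,7-tris(benzyloxy)-2-[3,4-bis(benzyloxy)phenyl]chroman-4-one
Product: 8 (2R,3S,4R)-3,5,7-tris(benzyloxy)-2-[3,4-bis(benzyloxy)phenyl]chroman-4-ol
Conditions: RuCl(p-cymene)[(S,S)-TsDPEN] (1 mol%), HCO2H/Et3N (5:2), EtOAc, 30 °C, to about half conversion
Reagents that add atoms: none
Why: Noyori–Ikariya asymmetric transfer hydrogenation run as a kinetic resolution, a known way to resolve 2-arylchroman-4-ones: the (S,S) catalyst delivers hydride to the carbonyl face that in the (2R,3R) enantiomer is also the substrate-preferred axial face, giving the all-equatorial (4R) alcohol, while the mismatched (2S,3S) ketone stays, is separated on silica and can be racemised with KOt-Bu (ring opening to the chalcone and reclosure) for reuse.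

Step 5
Reactants: 8 (2R,3S,4R)-3,5,7-tris(benzyloxy)-2-[3,4-bis(benzyloxy)phenyl]chroman-4-ol
Product: 9 (2R,3S)-3,5,7-tris(benzyloxy)-2-[3,4-bis(benzyloxy)phenyl]chromane (penta-O-benzyl-(+)-catechin)
Conditions: Et3SiH, CF3CO2H, CH2Cl2, −30 → 0 °C
Reagents that add atoms: none
Why: Ionic hydrogenation: the acid ionises the C4 hydroxyl to a benzylic cation stabilised by the three ring A oxygens and the silane reduces it; C2 and C3 should be untouched because the C2–O1 ether, next to the inductively withdrawing C3 oxygen, ionises far more slowly at this temperature.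

Step 6
Reactants: 9 (2R,3S)-3,5,7-tris(benzyloxy)-2-[3,4-bis(benzyloxy)phenyl]chromane
Product: 10 (2R,3S)-3,5,7-tris(benzyloxy)-2-[3,4-bis(benzyloxy)phenyl]-8-bromochromane
Conditions: NBS (1.0 equiv), CH2Cl2, −78 → 0 °C
Reagents that add atoms: N-bromosuccinimide, O=C1CCC(=O)N1Br
Why: Electrophilic aromatic bromination at C8, the ring A position flanked by the pyran oxygen and the known site of NBS attack on benzylated catechins; one equivalent at low temperature should spare C6 and ring B.

Step 7
Reactants: 5 3,4-bis(benzyloxy)benzaldehyde; 11 vinylmagnesium bromide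
Product: 12 rac-1-[3,4-bis(benzyloxy)phenyl]prop-2-en-1-ol
Conditions: THF, −78 → 0 °C; H2O
Reagents that add atoms: none
Why: Grignard 1,2-addition to the aldehyde; the new stereocenter is of no consequence because it is lost by ionisation in step 8.

Step 8
Reactants: 12 rac-1-[3,4-bis(benzyloxy)phenyl]prop-2-en-1-ol; 13 1,3,5-tris(benzyloxy)benzene
Product: 14 1,3,5-tris(benzyloxy)-2-[(2E)-3-[3,4-bis(benzyloxy)phenyl]prop-2-en-1-yl]benzene
Conditions: TsOH·H2O (5 mol%), CH2Cl2, 0 → 23 °C, 13 in twofold excess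
Reagents that add atoms: none
Why: Acid-catalysed Friedel–Crafts allylation through the 1-arylallyl cation, which the symmetric arene 13 should attack at the terminal carbon to give the conjugated E-alkene.

Step 9
Reactants: 14 1,3,5-tris(benzyloxy)-2-[(2E)-3-[3,4-bis(benzyloxy)phenyl]prop-2-en-1-yl]benzene
Product: 15 (2S,3S)-2-[3,4-bis(benzyloxy)phenyl]-3-[2,4,6-tris(benzyloxy)benzyl]oxirane
Conditions: L-fructose-derived Shi ketone (1,2:4,5-di-O-isopropylidene-β-L-erythro-2,3-hexodiulo-2,6-pyranose, 30 mol%), Oxone (2KHSO5·KHSO4·K2SO4), K2CO3, Bu4NHSO4, MeCN/CH2(OMe)2/aq. Na2B4O7–Na2EDTA buffer, 0 °C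
Reagents that add atoms: potassium peroxymonosulfate (KHSO5), [K+].[O-]S(=O)(=O)OO
Why: Shi asymmetric epoxidation by the chiral dioxirane through the spiro transition state; the L-series ketone should give the (S,S)-epoxide from this trans-disubstituted styrene, mirroring the (R,R) selectivity of the D-series ketone, and the basic buffer protects the acid-labile epoxide.

Step 10
Reactants: 10 (2R,3S)-3,5,7-tris(benzyloxy)-2-[3,4-bis(benzyloxy)phenyl]-8-bromochromane; 15 (2S,3S)-2-[3,4-bis(benzyloxy)phenyl]-3-[2,4,6-tris(benzyloxy)benzyl]oxirane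
Product: 17 (1S,2S)-1-[3,4-bis(benzyloxy)phenyl]-1-[(2R,3S)-3,5,7-tris(benzyloxy)-2-[3,4-bis(benzyloxy)phenyl]chroman-8-yl]-3-[2,4,6-tris(benzyloxy)phenyl]propan-2-ol, via aryllithium 16 (not isolated)
Conditions: n-BuLi, THF, −78 °C; 15, then BF3·OEt2, −78 °C; H2O
Reagents that add atoms: none
Why: Bromine–lithium exchange followed by BF3-assisted opening of the aryl epoxide by the aryllithium at the benzylic carbon, anti to the departing oxygen (inversion), which should set the (S)-diarylmethine center while the carbinol carbon keeps its (S) configuration from 15.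

Step 11
Reactants: 17 (1S,2S)-1-[3,4-bis(benzyloxy)phenyl]-1-[(2R,3S)-3,5,7-tris(benzyloxy)-2-[3,4-bis(benzyloxy)phenyl]chroman-8-yl]-3-[2,4,6-tris(benzyloxy)phenyl]propan-2-ol
Product: 18 (1S,2S)-1-(3,4-dihydroxyphenyl)-1-[(2R,3S)-2-(3,4-dihydroxyphenyl)-3,5,7-trihydroxychroman-8-yl]-3-(2,4,6-trihydroxyphenyl)propan-2-ol (CNP0175733.2)
Conditions: H2 (1 atm), Pd(OH)2/C, THF/MeOH, 23 °C, work-up under argon
Reagents that add atoms: none
Why: Hydrogenolysis of the ten benzyl ethers; the ring C benzylic ether and the four stereocenters should survive these mild conditions, as is usual for benzylated catechins.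

Compound list
1 | 1,3,5-trifluorobenzene | Fc1cc(F)cc(F)c1 | starting material
2 | 1,3-bis(benzyloxy)-5-fluorobenzene | Fc1cc(OCc2ccccc2)cc(OCc2ccccc2)c1 | intermediate
3 | 2-(benzyloxy)acetic acid | OC(=O)COCc1ccccc1 | starting material
4 | 2-(benzyloxy)-1-[2,4-bis(benzyloxy)-6-fluorophenyl]ethan-1-one | O=C(COCc1ccccc1)c1c(F)cc(OCc2ccccc2)cc1OCc1ccccc1 | intermediate
5 | 3,4-bis(benzyloxy)benzaldehyde | O=Cc1ccc(OCc2ccccc2)c(OCc2ccccc2)c1 | starting material
6 | potassium 2-(benzyloxy)-1-[3,4-bis(benzyloxy)phenyl]-3-[2,4-bis(benzyloxy)-6-fluorophenyl]-3-oxopropan-1-olate (stereoisomer mixture, not isolated) | [K+].[O-]C(c1ccc(OCc2ccccc2)c(OCc2ccccc2)c1)C(OCc1ccccc1)C(=O)c1c(F)cc(OCc2ccccc2)cc1OCc1ccccc1 | intermediate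
7 | rac-(2R,3R)-3,5,7-tris(benzyloxy)-2-[3,4-bis(benzyloxy)phenyl]chroman-4-one (2,3-trans; racemate, (2R,3R) enantiomer drawn) | C(c1ccccc1)O[C@H]2C(=O)c3c(OCc4ccccc4)cc(OCc4ccccc4)cc3O[C@@H]2c5ccc(OCc6ccccc6)c(OCc6ccccc6)c5 | intermediate
8 | (2R,3S,4R)-3,5,7-tris(benzyloxy)-2-[3,4-bis(benzyloxy)phenyl]chroman-4-ol | C(c1ccccc1)O[C@H]2[C@H](O)c3c(OCc4ccccc4)cc(OCc4ccccc4)cc3O[C@@H]2c5ccc(OCc6ccccc6)c(OCc6ccccc6)c5 | intermediate
9 | (2R,3S)-3,5,7-tris(benzyloxy)-2-[3,4-bis(benzyloxy)phenyl]chromane (penta-O-benzyl-(+)-catechin) | C(c1ccccc1)O[C@H]2Cc3c(OCc4ccccc4)cc(OCc4ccccc4)cc3O[C@@H]2c5ccc(OCc6ccccc6)c(OCc6ccccc6)c5 | intermediate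
10 | (2R,3S)-3,5,7-tris(benzyloxy)-2-[3,4-bis(benzyloxy)phenyl]-8-bromochromane | C(c1ccccc1)O[C@H]2Cc3c(OCc4ccccc4)cc(OCc4ccccc4)c(Br)c3O[C@@H]2c5ccc(OCc6ccccc6)c(OCc6ccccc6)c5 | intermediate
11 | vinylmagnesium bromide | C=C[Mg]Br | starting material
12 | rac-1-[3,4-bis(benzyloxy)phenyl]prop-2-en-1-ol | OC(C=C)c1ccc(OCc2ccccc2)c(OCc2ccccc2)c1 | intermediate
13 | 1,3,5-tris(benzyloxy)benzene | c1ccccc1COc1cc(OCc2ccccc2)cc(OCc2ccccc2)c1 | starting material
14 | 1,3,5-tris(benzyloxy)-2-[(2E)-3-[3,4-bis(benzyloxy)phenyl]prop-2-en-1-yl]benzene | C(/C=C/c1ccc(OCc2ccccc2)c(OCc2ccccc2)c1)c1c(OCc2ccccc2)cc(OCc2ccccc2)cc1OCc1ccccc1 | intermediate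
15 | (2S,3S)-2-[3,4-bis(benzyloxy)phenyl]-3-[2,4,6-tris(benzyloxy)benzyl]oxirane | c1ccccc1COc1cc(OCc2ccccc2)c(C[C@@H]2O[C@H]2c2ccc(OCc3ccccc3)c(OCc3ccccc3)c2)c(OCc2ccccc2)c1 | intermediate
16 | [(2R,3S)-3,5,7-tris(benzyloxy)-2-[3,4-bis(benzyloxy)phenyl]chroman-8-yl]lithium (not isolated) | C(c1ccccc1)O[C@H]2Cc3c(OCc4ccccc4)cc(OCc4ccccc4)c([Li])c3O[C@@H]2c5ccc(OCc6ccccc6)c(OCc6ccccc6)c5 | intermediate
17 | (1S,2S)-1-[3,4-bis(benzyloxy)phenyl]-1-[(2R,3S)-3,5,7-tris(benzyloxy)-2-[3,4-bis(benzyloxy)phenyl]chroman-8-yl]-3-[2,4,6-tris(benzyloxy)phenyl]propan-2-ol | c1ccccc1COc1cc(OCc2ccccc2)c(C[C@H](O)[C@@H](c2ccc(OCc3ccccc3)c(OCc3ccccc3)c2)c2c(OCc3ccccc3)cc(OCc3ccccc3)c3c2O[C@H](c2ccc(OCc4ccccc4)c(OCc4ccccc4)c2)[C@@H](OCc2ccccc2)C3)c(OCc2ccccc2)c1 | intermediate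
18 | (1S,2S)-1-(3,4-dihydroxyphenyl)-1-[(2R,3S)-2-(3,4-dihydroxyphenyl)-3,5,7-trihydroxychroman-8-yl]-3-(2,4,6-trihydroxyphenyl)propan-2-ol | Oc1cc(O)c(C[C@H](O)[C@@H](c2ccc(O)c(O)c2)c2c(O)cc(O)c3c2O[C@H](c2ccc(O)c(O)c2)[C@@H](O)C3)c(O)c1 | target

Total step count: 11. Longest linear sequence: 8 steps (steps 1 to 6, then 10 and 11).

Steps most likely to fail

Step 10. The hindered, doubly ortho-oxygenated aryllithium may react too slowly, so that the Lewis acid rearranges the electron-rich epoxide to a ketone first. The epoxide may also ionise fully, so that inversion at the benzylic carbon is eroded. The fallback sets out from 9 and 15 and comes back at 17. The non-brominated ether 9, in threefold excess, is used as a π-nucleophile in a Friedel–Crafts opening of 15 in (CF3)2CHOH at 0 °C. This is a known stereoinvertive arylation of aryl epoxides at the benzylic carbon, in which the hydrogen-bonding solvent activates the epoxide without a metal Lewis acid. C8 of ring A, the position that couples in benzylated catechins, is the expected site of attack. No further compound is made (F0).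

Step 4. Hydride transfer to the electron-rich, doubly flanked C4 carbonyl may be slow, or the discrimination between the enantiomers of 7 may be too small. The fallback sets out from 7 and comes back at 9. Racemic 7 is reduced without selection by NaBH4 in THF/MeOH, which gives 8 together with its enantiomer (2S,3R,4S)-3,5,7-tris(benzyloxy)-2-[3,4-bis(benzyloxy)phenyl]chroman-4-ol F1. The mixture is deoxygenated as in step 5 to 9 and its enantiomer (2S,3R)-3,5,7-tris(benzyloxy)-2-[3,4-bis(benzyloxy)phenyl]chromane F2. The two are separated by preparative supercritical-fluid chromatography on an amylose tris(3,5-dimethylphenylcarbamate) phase, and 9 goes on to step 6.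

Step 3. Loss of water from the potassium aldolate to the α-benzyloxychalcone, or displacement of fluoride by tert-butoxide, may compete with ring closure. The fallback sets out from 4 and 5 and comes back at 7. The lithium enolate of 4 (LDA, THF, −78 °C) is added to 5 and the aldolate is protonated at −78 °C with AcOH. This allows 2-(benzyloxy)-3-[3,4-bis(benzyloxy)phenyl]-1-[2,4-bis(benzyloxy)-6-fluorophenyl]-3-hydroxypropan-1-one F3 to be isolated as a diastereomer mixture. F3 is then cyclised separately with Cs2CO3 in DMF at 23 °C, a non-nucleophilic base under which the intramolecular SNAr and the equilibration of C3 to the trans isomer should proceed.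

Further compounds
F0 | step 10 | none | none
F1 | step 4 | (2S,3R,4S)-3,5,7-tris(benzyloxy)-2-[3,4-bis(benzyloxy)phenyl]chroman-4-ol | C(c1ccccc1)O[C@@H]2[C@@H](O)c3c(OCc4ccccc4)cc(OCc4ccccc4)cc3O[C@H]2c5ccc(OCc6ccccc6)c(OCc6ccccc6)c5
F2 | step 4 | (2S,3R)-3,5,7-tris(benzyloxy)-2-[3,4-bis(benzyloxy)phenyl]chromane | C(c1ccccc1)O[C@@H]2Cc3c(OCc4ccccc4)cc(OCc4ccccc4)cc3O[C@H]2c5ccc(OCc6ccccc6)c(OCc6ccccc6)c5
F3 | step 3 | 2-(benzyloxy)-3-[3,4-bis(benzyloxy)phenyl]-1-[2,4-bis(benzyloxy)-6-fluorophenyl]-3-hydroxypropan-1-one (diastereomer mixture) | OC(c1ccc(OCc2ccccc2)c(OCc2ccccc2)c1)C(OCc1ccccc1)C(=O)c1c(F)cc(OCc2ccccc2)cc1OCc1ccccc1
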